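**Charge length.** In the asked flask free monomer outnumbers initiator by 50.0 to one. This ratio is the charge length: the average length if the whole charge of free monomer stood in chains, one chain per initiator. Multiplied by the fraction in chains, it gives the floor length: a chain begun costs one initiator.

the same everywhere: free monomer 0.80 M
- ash: initiator 2 mol%; the very flask that is asked about, followed so far
- alder: initiator 1.3 mol%; run made earlier
- flask: initiator 2 mol%; time 4.0 d

ash run (percent of the free monomer charged)

| time / h | monomer in chains / % | free monomer / % |
|---|---|---|
| 8.00 | 32 | 68 |
| 15.0 | 52 | 47 |
| 25.0 | 74 | 29 |
| 30.0 | 76 | 24 |
| 40.0 | 82 | 15 |
| 50.0 | 87 | 13 |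

alder run (percent of the free monomer charged)

| time / d | monomer in chains / % | free monomer / % |
|---|---|---|
| 0.208 | 17 | 85 |
| 0.333 | 20 | 79 |
| 0.625 | 39 | 62 |
| 1.04 | 56 | 43 |
| 1.67 | 75 | 30 |
| 3.00 | 88 | 13 |

(scatter of a reading: 1.5 percentage points)

* whether the average number of monomer units in a chain (chains begun, living or dead) reaches 40 by 4.0 d (no / yes)
* average number of monomer units in a chain (chains begun, living or dead) at 4.0 d

- the average divides the monomer in chains by the number of chains begun, living and dead together
- on the list of suspects stand: free monomer + initiator -> living end + monomer in chains; free monomer + living end -> monomer in chains + living end; monomer in chains + living end -> free monomer + living end; initiator -> spent initiator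
- the earlier runs do not show the number of chains; that part of a forecast is a guess

**Two extremes.** Ash is the asked flask followed so far. If each initiator begins a chain, ash at 50.0 h reads 87% in chains, so its length reads about 43.5, already above 40. If instead decay takes half of the initiator, the same reading gives a length twice as great. The readings do not show the number of chains, so the share of initiator that begins chains remains a guess, and this lower end is a chosen one, not a limit.

**The reckoning.** This reckoning replaces each unknown by a mean: the share is taken midway between the two chosen ends, and monomer in chains midway between the last ash reading, 87%, and the whole charge. This gives about 62.3, so the reckoning says yes. The forecast also says yes but gives 48, holding of initiator lost to decay that “the early kinetics give little sign of that”.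

**The flask.** The flask gives yes and 71.6 at 4.0 d, passing 40 at 0.626 d.

    free monomer + initiator → living end + monomer in chains (k = 2.40 × 10⁻⁴ /M/s)
    free monomer + living end → monomer in chains + living end, rate k2*[living end]*[free monomer] (k = 0.00150 /M/s)
    monomer in chains + living end → free monomer + living end, rate k3*[living end] as long as [monomer in chains] is above zero (k = 6.60 × 10⁻⁵ /s)
    initiator → spent initiator (k = 9.70 × 10⁻⁵ /s)

**Two exits.** At 4.0 d the flask holds 94.1% in chains, so its floor length is 47.0, and floor over length puts the share of initiator that began chains at 65.7%. At the charge of free monomer, the start of the run, the exit of an initiator into a chain runs about twice as fast as its exit by decay, 1.92 × 10⁻⁴ /s against 9.7 × 10⁻⁵ /s.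

The earlier runs and the new flask were computed for an exercise; scatter was added.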